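**Strategy**

The target is cut in the middle of its ArCH2–CH2O ethylene bridge. Each methylene is the α-carbon of an accessible carboxylic acid: the OCH2 carbon that of an O-acylglycolic acid built on the dihydropyran acid, the ArCH2 carbon that of 3,4-dihydroxyphenylacetic acid. A nickel-electrocatalytic doubly decarboxylative cross-coupling of the two N-hydroxyphthalimide esters therefore joins the complete 3,4-dihydro-2H-pyran core (vinylogous carbonate O1–C6=C5–CO2Me, stereotriad C2/C3/C4) to the protected catechol in one operation, with loss of two CO2. The core comes from an Evans aldol, ring-closing metathesis, a Mukaiyama–Michael addition and an acyl-lactone rearrangement.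

Key step: step 15

Remark: the pyran atoms are numbered O1, C2 (CH3), C3 (CH2O), C4 (CH2CO), C5 (CO2CH3), C6. The enamine geometry of 12 and the configurations at C5 and C6 of 13 are irrelevant, because these centres become sp2 in 14.

**Route**

Step 1
Reactants: 1 (S)-4-benzyloxazolidin-2-one; 2 (E)-but-2-enoyl chloride
Product: 3 (S)-4-benzyl-3-[(E)-but-2-enoyl]oxazolidin-2-one
Conditions: n-BuLi, THF, −78 °C; then 2, −78 → 0 °C
Reagents that add atoms: none
Why: N-acylation of the lithiated oxazolidinone by the acid chloride is the standard entry to Evans imides and touches no stereocentre.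

Step 2
Reactants: 3 (S)-4-benzyl-3-[(E)-but-2-enoyl]oxazolidin-2-one; 4 acetaldehyde
Product: 5 (S)-4-benzyl-3-[(2S,3R)-2-ethenyl-3-hydroxybutanoyl]oxazolidin-2-one
Conditions: Bu2BOTf, Et3N, CH2Cl2, −78 → 0 °C; then 4, −78 °C; H2O2, pH 7 buffer, MeOH
Reagents that add atoms: none
Why: Evans syn-aldol: the (Z)-boron dienolate of the crotonyl imide adds to acetaldehyde at its α-carbon through a Zimmerman–Traxler chair on the face away from the benzyl group of the (S)-auxiliary, which sets the later C2 and C3 as the (2S,3R)-syn pair and leaves the vinyl group unconjugated.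

Step 3
Reactants: 5 (S)-4-benzyl-3-[(2S,3R)-2-ethenyl-3-hydroxybutanoyl]oxazolidin-2-one
Product: 6 (2R,3R)-2-ethenylbutane-1,3-diol
Conditions: LiBH4, MeOH (1 equiv), THF, 0 °C
Reagents that add atoms: none
Why: Reductive cleavage of the N-acyloxazolidinone with borohydride should give the primary alcohol and the recoverable auxiliary without epimerising the α-centre.

Step 4
Reactants: 6 (2R,3R)-2-ethenylbutane-1,3-diol
Product: 7 (2R,3R)-3-{[tert-butyl(diphenyl)silyl]oxymethyl}pent-4-en-2-ol
Conditions: TBDPSCl, imidazole, CH2Cl2, 0 °C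
Reagents that add atoms: tert-butyl(chloro)diphenylsilane, CC(C)(C)[Si](Cl)(c1ccccc1)c1ccccc1
Why: The bulky silyl chloride should silylate the primary hydroxyl selectively over the secondary one, giving an ether that withstands the later acidic methanol.

Step 5
Reactants: 7 (2R,3R)-3-{[tert-butyl(diphenyl)silyl]oxymethyl}pent-4-en-2-ol
Product: 8 (2R,3R)-3-{[tert-butyl(diphenyl)silyl]oxymethyl}pent-4-en-2-yl prop-2-enoate
Conditions: acryloyl chloride, iPr2NEt, DMAP (cat.), CH2Cl2, −20 → 0 °C
Reagents that add atoms: acryloyl chloride, C=CC(Cl)=O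
Why: O-acylation of the secondary alcohol with the acid chloride under amine base is routine and installs the second alkene for ring closure.

Step 6
Reactants: 8 (2R,3R)-3-{[tert-butyl(diphenyl)silyl]oxymethyl}pent-4-en-2-yl prop-2-enoate
Product: 9 (5R,6R)-5-{[tert-butyl(diphenyl)silyl]oxymethyl}-6-methyl-5,6-dihydro-2H-pyran-2-one
Conditions: Grubbs second-generation catalyst (5 mol%), CH2Cl2 (dilute), 40 °C
Reagents that add atoms: none
Why: Ring-closing metathesis of the acrylate with the terminal vinyl group should close the six-membered α,β-unsaturated δ-lactone with loss of ethene and without affecting the two stereocentres.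

Step 7
Reactants: 9 (5R,6R)-5-{[tert-butyl(diphenyl)silyl]oxymethyl}-6-methyl-5,6-dihydro-2H-pyran-2-one
Product: 11 methyl 2-[(2R,3R,4R)-3-{[tert-butyl(diphenyl)silyl]oxymethyl}-2-methyl-6-oxooxan-4-yl]acetate, via silyl ketene acetal 10 (not isolated)
Conditions: 1-(tert-butyldimethylsilyloxy)-1-methoxyethene, Tf2NH (5 mol%), CH2Cl2, −78 → −40 °C; then 1 M HCl, THF, 0 °C
Reagents that add atoms: 1-(tert-butyldimethylsilyloxy)-1-methoxyethene, C=C(OC)O[Si](C)(C)C(C)(C)C
Why: Mukaiyama–Michael addition: the silyl triflimide formed in situ activates the lactone and the ketene silyl acetal attacks C4 in 1,4-fashion on the face anti to the neighbouring CH2OTBDPS group, which sets the third stereocentre trans to it (all three substituents equatorial) and gives the silyl ketene acetal 10 that is hydrolysed on work-up.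

Step 8
Reactants: 11 methyl 2-[(2R,3R,4R)-3-{[tert-butyl(diphenyl)silyl]oxymethyl}-2-methyl-6-oxooxan-4-yl]acetate
Product: 12 methyl 2-[(2R,3R,4S,5E)-3-{[tert-butyl(diphenyl)silyl]oxymethyl}-5-(dimethylaminomethylidene)-2-methyl-6-oxooxan-4-yl]acetate
Conditions: tert-butoxybis(dimethylamino)methane, toluene, 80 °C
Reagents that add atoms: tert-butoxybis(dimethylamino)methane (Bredereck's reagent), CN(C)C(OC(C)(C)C)N(C)C
Why: Aminomethylenation with Bredereck's reagent should occur at the lactone α-methylene, which is more acidic than that of the acyclic methyl ester, and introduces the future C6 at the formyl oxidation level.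

Step 9
Reactants: 12 methyl 2-[(2R,3R,4S,5E)-3-{[tert-butyl(diphenyl)silyl]oxymethyl}-5-(dimethylaminomethylidene)-2-methyl-6-oxooxan-4-yl]acetate
Product: 14 methyl (2R,3R,4S)-3-{[tert-butyl(diphenyl)silyl]oxymethyl}-4-(2-methoxy-2-oxoethyl)-2-methyl-3,4-dihydro-2H-pyran-5-carboxylate, via cyclic methyl acetal 13 (not isolated)
Conditions: AcCl (3 equiv), MeOH, 0 °C → rt; concentrate; then TsOH (cat.), toluene, 80 °C
Reagents that add atoms: methanol, CO
Why: Acyl-lactone (Korte) rearrangement: HCl/MeOH converts the enaminone into the acetal and opens the lactone to the methyl ester, the freed C2 hydroxyl closes onto the acetal carbon to give the 6-methoxytetrahydropyran 13, and acid-catalysed loss of methanol gives the conjugated enol ether without touching the three stereocentres.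

Step 10
Reactants: 14 methyl (2R,3R,4S)-3-{[tert-butyl(diphenyl)silyl]oxymethyl}-4-(2-methoxy-2-oxoethyl)-2-methyl-3,4-dihydro-2H-pyran-5-carboxylate
Product: 15 2-[(2R,3R,4S)-3-{[tert-butyl(diphenyl)silyl]oxymethyl}-5-(methoxycarbonyl)-2-methyl-3,4-dihydro-2H-pyran-4-yl]acetic acid
Conditions: LiOH (1.2 equiv), THF/H2O, 0 °C; then 1 M HCl to pH 3, 0 °C
Reagents that add atoms: lithium hydroxide, [Li+].[OH-]
Why: Chemoselective saponification: the saturated acetate ester should hydrolyse much faster than the C5 ester, whose carbonyl is deactivated as a vinylogous carbonate by the ring oxygen.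

Step 11
Reactants: 15 2-[(2R,3R,4S)-3-{[tert-butyl(diphenyl)silyl]oxymethyl}-5-(methoxycarbonyl)-2-methyl-3,4-dihydro-2H-pyran-4-yl]acetic acid
Product: 16 2-oxo-2-(prop-2-enyloxy)ethyl 2-[(2R,3R,4S)-3-{[tert-butyl(diphenyl)silyl]oxymethyl}-5-(methoxycarbonyl)-2-methyl-3,4-dihydro-2H-pyran-4-yl]acetate
Conditions: allyl bromoacetate, Cs2CO3, DMF, rt
Reagents that add atoms: allyl bromoacetate, C=CCOC(=O)CBr
Why: SN2 O-alkylation of the caesium carboxylate by the α-bromo ester attaches the glycolate carbon that will become the OCH2 of the side chain.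

Step 12
Reactants: 16 2-oxo-2-(prop-2-enyloxy)ethyl 2-[(2R,3R,4S)-3-{[tert-butyl(diphenyl)silyl]oxymethyl}-5-(methoxycarbonyl)-2-methyl-3,4-dihydro-2H-pyran-4-yl]acetate
Product: 17 2-({2-[(2R,3R,4S)-3-{[tert-butyl(diphenyl)silyl]oxymethyl}-5-(methoxycarbonyl)-2-methyl-3,4-dihydro-2H-pyran-4-yl]acetyl}oxy)acetic acid
Conditions: Pd(PPh3)4 (cat.), morpholine, THF, rt; dilute acid work-up
Reagents that add atoms: none
Why: Tsuji–Trost deallylation: Pd(0) ionises the allyl ester and morpholine traps the π-allyl unit, under neutral conditions that spare the silyl ether, the enol ether and both remaining esters.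

Step 13
Reactants: 18 3,4-dihydroxyphenylacetic acid
Product: 20 2-[3,4-bis(tert-butyldimethylsilyloxy)phenyl]acetic acid, via tris-silylated silyl ester 19 (not isolated)
Conditions: TBSCl (3.3 equiv), imidazole, DMF, rt; then AcOH/THF/H2O, rt
Reagents that add atoms: tert-butyl(chloro)dimethylsilane, CC(C)(C)[Si](C)(C)Cl
Why: Exhaustive silylation followed by mild aqueous acid should hydrolyse only the labile silyl ester and leave both aryl silyl ethers.

Step 14
Reactants: 20 2-[3,4-bis(tert-butyldimethylsilyloxy)phenyl]acetic acid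
Product: 21 1,3-dioxoisoindolin-2-yl 2-[3,4-bis(tert-butyldimethylsilyloxy)phenyl]acetate
Conditions: N-hydroxyphthalimide, DIC, DMAP (cat.), CH2Cl2, rt
Reagents that add atoms: N-hydroxyphthalimide, O=C1c2ccccc2C(=O)N1O
Why: Carbodiimide (Steglich-type) esterification with N-hydroxyphthalimide gives the redox-active ester of the arylacetic acid.

Step 15
Reactants: 17 2-({2-[(2R,3R,4S)-3-{[tert-butyl(diphenyl)silyl]oxymethyl}-5-(methoxycarbonyl)-2-methyl-3,4-dihydro-2H-pyran-4-yl]acetyl}oxy)acetic acid; 21 1,3-dioxoisoindolin-2-yl 2-[3,4-bis(tert-butyldimethylsilyloxy)phenyl]acetate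
Product: 23 methyl (2R,3R,4S)-4-{2-[2-(3,4-bis(tert-butyldimethylsilyloxy)phenyl)ethoxy]-2-oxoethyl}-3-{[tert-butyl(diphenyl)silyl]oxymethyl}-2-methyl-3,4-dihydro-2H-pyran-5-carboxylate, via core redox-active ester 22 (not isolated)
Conditions: 17, N-hydroxyphthalimide, DIC, DMAP (cat.), NMP, rt; then 21 (3 equiv), NiCl2·6H2O (20 mol%), 2,2':6',2''-terpyridine (20 mol%), AgNO3 (0.3 equiv), NaI, NMP, Mg(+)/RVC(−), constant current, rt
Reagents that add atoms: none
Why: Both N-acyloxyphthalimides are reduced by low-valent nickel at the silver-nanoparticle-coated cathode, lose phthalimide anion and CO2 and give the acyloxymethyl radical from 22 and the 3,4-bis(silyloxy)benzyl radical from 21; the terpyridine–nickel catalyst captures the first as an alkylnickel species, intercepts the second to reach a dialkylnickel(III) complex and reductively eliminates the CH2–CH2 bond, while the magnesium anode supplies the electrons. The closest known reaction type is the nickel-electrocatalytic doubly decarboxylative C(sp3)–C(sp3) cross-coupling of two alkyl redox-active esters, applied here to a primary α-acyloxy and a primary benzylic partner. No ring is closed and no stereocentre is formed; C2, C3 and C4 of the dihydropyran are remote from both radical sites and cannot epimerise. The step needs cross- over homo-coupling, which is secured by the threefold excess of the cheap ester 21 and by the different lifetimes of the radicals (a short-lived acyloxymethyl radical that is metalated quickly, a longer-lived benzylic radical that adds to the resulting alkylnickel). It also needs chemoselective reduction, which holds because the N–O esters are reduced far more easily than the vinylogous carbonate, the alkyl esters and the silyl ethers, and because neither alkylnickel intermediate has a β-hydrogen to eliminate.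

Step 16
Reactants: 23 methyl (2R,3R,4S)-4-{2-[2-(3,4-bis(tert-butyldimethylsilyloxy)phenyl)ethoxy]-2-oxoethyl}-3-{[tert-butyl(diphenyl)silyl]oxymethyl}-2-methyl-3,4-dihydro-2H-pyran-5-carboxylate
Product: 24 methyl (2R,3R,4S)-4-{2-[2-(3,4-dihydroxyphenyl)ethoxy]-2-oxoethyl}-3-(hydroxymethyl)-2-methyl-3,4-dihydro-2H-pyran-5-carboxylate (CNP0204147.1)
Conditions: HF·pyridine, pyridine, THF, 0 °C → rt
Reagents that add atoms: none
Why: Buffered fluoride-mediated global desilylation should remove the alkyl TBDPS ether and both aryl TBS ethers under non-basic conditions, which avoids lactonisation of the freed primary alcohol onto the side-chain ester and leaves the enol ether intact.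

**Compound list**

1 | (S)-4-benzyloxazolidin-2-one | O=C1N[C@@H](Cc2ccccc2)CO1 | starting material
2 | (E)-but-2-enoyl chloride | C/C=C/C(Cl)=O | starting material
3 | (S)-4-benzyl-3-[(E)-but-2-enoyl]oxazolidin-2-one | C/C=C/C(=O)N1[C@@H](Cc2ccccc2)COC1=O | intermediate
4 | acetaldehyde | CC=O | starting material
5 | (S)-4-benzyl-3-[(2S,3R)-2-ethenyl-3-hydroxybutanoyl]oxazolidin-2-one | C[C@@H](O)[C@H](C=C)C(=O)N1[C@@H](Cc2ccccc2)COC1=O | intermediate
6 | (2R,3R)-2-ethenylbutane-1,3-diol | C[C@@H](O)[C@H](C=C)CO | intermediate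
7 | (2R,3R)-3-{[tert-butyl(diphenyl)silyl]oxymethyl}pent-4-en-2-ol | C[C@@H](O)[C@H](C=C)CO[Si](c1ccccc1)(c1ccccc1)C(C)(C)C | intermediate
8 | (2R,3R)-3-{[tert-butyl(diphenyl)silyl]oxymethyl}pent-4-en-2-yl prop-2-enoate | C[C@@H](OC(=O)C=C)[C@H](C=C)CO[Si](c1ccccc1)(c1ccccc1)C(C)(C)C | intermediate
9 | (5R,6R)-5-{[tert-butyl(diphenyl)silyl]oxymethyl}-6-methyl-5,6-dihydro-2H-pyran-2-one | C[C@H]1OC(=O)C=C[C@@H]1CO[Si](c1ccccc1)(c1ccccc1)C(C)(C)C | intermediate
10 | methyl 2-[(2R,3R,4S)-6-(tert-butyldimethylsilyloxy)-3-{[tert-butyl(diphenyl)silyl]oxymethyl}-2-methyl-3,4-dihydro-2H-pyran-4-yl]acetate (silyl ketene acetal) | C[C@H]1OC(O[Si](C)(C)C(C)(C)C)=C[C@@H](CC(=O)OC)[C@@H]1CO[Si](c1ccccc1)(c1ccccc1)C(C)(C)C | intermediate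
11 | methyl 2-[(2R,3R,4R)-3-{[tert-butyl(diphenyl)silyl]oxymethyl}-2-methyl-6-oxooxan-4-yl]acetate | C[C@H]1OC(=O)C[C@@H](CC(=O)OC)[C@@H]1CO[Si](c1ccccc1)(c1ccccc1)C(C)(C)C | intermediate
12 | methyl 2-[(2R,3R,4S,5E)-3-{[tert-butyl(diphenyl)silyl]oxymethyl}-5-(dimethylaminomethylidene)-2-methyl-6-oxooxan-4-yl]acetate | C[C@H]1OC(=O)/C(=C/N(C)C)[C@@H](CC(=O)OC)[C@@H]1CO[Si](c1ccccc1)(c1ccccc1)C(C)(C)C | intermediate
13 | methyl (2R,3R,4S)-3-{[tert-butyl(diphenyl)silyl]oxymethyl}-6-methoxy-4-(2-methoxy-2-oxoethyl)-2-methyloxane-5-carboxylate (mixture at C5 and C6) | COC(=O)C1C(OC)O[C@H](C)[C@@H](CO[Si](c2ccccc2)(c2ccccc2)C(C)(C)C)[C@@H]1CC(=O)OC | intermediate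
14 | methyl (2R,3R,4S)-3-{[tert-butyl(diphenyl)silyl]oxymethyl}-4-(2-methoxy-2-oxoethyl)-2-methyl-3,4-dihydro-2H-pyran-5-carboxylate | COC(=O)C1=CO[C@H](C)[C@@H](CO[Si](c2ccccc2)(c2ccccc2)C(C)(C)C)[C@@H]1CC(=O)OC | intermediate
15 | 2-[(2R,3R,4S)-3-{[tert-butyl(diphenyl)silyl]oxymethyl}-5-(methoxycarbonyl)-2-methyl-3,4-dihydro-2H-pyran-4-yl]acetic acid | COC(=O)C1=CO[C@H](C)[C@@H](CO[Si](c2ccccc2)(c2ccccc2)C(C)(C)C)[C@@H]1CC(=O)O | intermediate
16 | 2-oxo-2-(prop-2-enyloxy)ethyl 2-[(2R,3R,4S)-3-{[tert-butyl(diphenyl)silyl]oxymethyl}-5-(methoxycarbonyl)-2-methyl-3,4-dihydro-2H-pyran-4-yl]acetate | COC(=O)C1=CO[C@H](C)[C@@H](CO[Si](c2ccccc2)(c2ccccc2)C(C)(C)C)[C@@H]1CC(=O)OCC(=O)OCC=C | intermediate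
17 | 2-({2-[(2R,3R,4S)-3-{[tert-butyl(diphenyl)silyl]oxymethyl}-5-(methoxycarbonyl)-2-methyl-3,4-dihydro-2H-pyran-4-yl]acetyl}oxy)acetic acid | COC(=O)C1=CO[C@H](C)[C@@H](CO[Si](c2ccccc2)(c2ccccc2)C(C)(C)C)[C@@H]1CC(=O)OCC(=O)O | intermediate
18 | 3,4-dihydroxyphenylacetic acid | OC(=O)Cc1ccc(O)c(O)c1 | starting material
19 | tert-butyldimethylsilyl 2-[3,4-bis(tert-butyldimethylsilyloxy)phenyl]acetate | CC(C)(C)[Si](C)(C)OC(=O)Cc1ccc(O[Si](C)(C)C(C)(C)C)c(O[Si](C)(C)C(C)(C)C)c1 | intermediate
20 | 2-[3,4-bis(tert-butyldimethylsilyloxy)phenyl]acetic acid | OC(=O)Cc1ccc(O[Si](C)(C)C(C)(C)C)c(O[Si](C)(C)C(C)(C)C)c1 | intermediate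
21 | 1,3-dioxoisoindolin-2-yl 2-[3,4-bis(tert-butyldimethylsilyloxy)phenyl]acetate | O=C(Cc1ccc(O[Si](C)(C)C(C)(C)C)c(O[Si](C)(C)C(C)(C)C)c1)ON1C(=O)c2ccccc2C1=O | intermediate
22 | 1,3-dioxoisoindolin-2-yl 2-({2-[(2R,3R,4S)-3-{[tert-butyl(diphenyl)silyl]oxymethyl}-5-(methoxycarbonyl)-2-methyl-3,4-dihydro-2H-pyran-4-yl]acetyl}oxy)acetate | COC(=O)C1=CO[C@H](C)[C@@H](CO[Si](c2ccccc2)(c2ccccc2)C(C)(C)C)[C@@H]1CC(=O)OCC(=O)ON1C(=O)c2ccccc2C1=O | intermediate
23 | methyl (2R,3R,4S)-4-{2-[2-(3,4-bis(tert-butyldimethylsilyloxy)phenyl)ethoxy]-2-oxoethyl}-3-{[tert-butyl(diphenyl)silyl]oxymethyl}-2-methyl-3,4-dihydro-2H-pyran-5-carboxylate | COC(=O)C1=CO[C@H](C)[C@@H](CO[Si](c2ccccc2)(c2ccccc2)C(C)(C)C)[C@@H]1CC(=O)OCCc1ccc(O[Si](C)(C)C(C)(C)C)c(O[Si](C)(C)C(C)(C)C)c1 | intermediate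
24 | methyl (2R,3R,4S)-4-{2-[2-(3,4-dihydroxyphenyl)ethoxy]-2-oxoethyl}-3-(hydroxymethyl)-2-methyl-3,4-dihydro-2H-pyran-5-carboxylate | COC(=O)C1=CO[C@H](C)[C@@H](CO)[C@@H]1CC(=O)OCCc1ccc(O)c(O)c1 | target

**Step count**

Total: 16 steps. Longest linear sequence: 14 steps (steps 1–12, 15, 16); steps 13 and 14 form the two-step arene branch.

**Steps most likely to fail**

Step 15. The benzylic radical may dimerise faster than it is intercepted by nickel, and the acyloxymethyl partner may be lost to simple reduction, so that cross-coupling is outrun by homo-coupling and protodecarboxylation. The fallback forms the same CH2–CH2 bond from a defined nucleophile and a defined electrophile; it sets out from acid 15 and comes back to the route at the target 24. Acid 15 would be converted with chloromethyl chlorosulfate (NaHCO3, Bu4NHSO4, CH2Cl2/H2O) into the chloromethyl ester F1, and sodium iodide in acetone would give the iodomethyl ester F2. Commercial 3,4-bis(benzyloxy)benzyl chloride would be inserted with zinc dust/LiCl in THF to give the benzylic zinc chloride F3. A nickel-catalysed Negishi coupling of F2 with F3 (Ni(acac)2, 4-fluorostyrene, Bu4NI, THF/NMP, −10 °C) should give the dibenzyl-protected phenethyl ester F4. Hydrogenolysis (H2, Pd/C, EtOAc) would free the catechol F5, and HF·pyridine as in step 16 would give 24.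

Step 7. Addition to the hindered lactone may be slow, or the nucleophile may approach syn to the CH2OTBDPS group for stereoelectronic reasons, so that facial selectivity at C4 is poor. The fallback replaces kinetic control by thermodynamic control; it sets out from lactone 9 and comes back at lactone 11. Sodium dimethyl malonate (cat. NaH, dimethyl malonate, THF, 0 °C → rt) adds reversibly and should settle on the all-equatorial malonate adduct F6, which Krapcho demethoxycarbonylation (LiCl, wet DMSO, 140 °C) would convert into 11.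

Step 9. The strong acid needed to turn the enaminone into the acetal and open the lactone may also erode the silyl ether, after which the primary hydroxyl could close onto C6 and give the regioisomeric pyran; elimination of methanol may also stay incomplete. The fallback installs C6 directly as an acetal so that only mild acid is needed; it sets out from lactone 9 and comes back at diester 14. In the flask of step 7 the silyl ketene acetal 10 would be treated with trimethyl orthoformate and TMSOTf (CH2Cl2, −78 °C) to give the α-(dimethoxymethyl) lactone F7. Camphorsulfonic acid (cat.) in methanol at rt, then PPTS in toluene at 80 °C, should take F7 through 13 to 14.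

**Further compounds**

F1 | step 15 | chloromethyl 2-[(2R,3R,4S)-3-{[tert-butyl(diphenyl)silyl]oxymethyl}-5-(methoxycarbonyl)-2-methyl-3,4-dihydro-2H-pyran-4-yl]acetate | COC(=O)C1=CO[C@H](C)[C@@H](CO[Si](c2ccccc2)(c2ccccc2)C(C)(C)C)[C@@H]1CC(=O)OCCl
F2 | step 15 | iodomethyl 2-[(2R,3R,4S)-3-{[tert-butyl(diphenyl)silyl]oxymethyl}-5-(methoxycarbonyl)-2-methyl-3,4-dihydro-2H-pyran-4-yl]acetate | COC(=O)C1=CO[C@H](C)[C@@H](CO[Si](c2ccccc2)(c2ccccc2)C(C)(C)C)[C@@H]1CC(=O)OCI
F3 | step 15 | [3,4-bis(benzyloxy)benzyl]zinc chloride | Cl[Zn]Cc1ccc(OCc2ccccc2)c(OCc2ccccc2)c1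
F4 | step 15 | methyl (2R,3R,4S)-4-{2-[2-(3,4-bis(benzyloxy)phenyl)ethoxy]-2-oxoethyl}-3-{[tert-butyl(diphenyl)silyl]oxymethyl}-2-methyl-3,4-dihydro-2H-pyran-5-carboxylate | COC(=O)C1=CO[C@H](C)[C@@H](CO[Si](c2ccccc2)(c2ccccc2)C(C)(C)C)[C@@H]1CC(=O)OCCc1ccc(OCc2ccccc2)c(OCc2ccccc2)c1
F5 | step 15 | methyl (2R,3R,4S)-3-{[tert-butyl(diphenyl)silyl]oxymethyl}-4-{2-[2-(3,4-dihydroxyphenyl)ethoxy]-2-oxoethyl}-2-methyl-3,4-dihydro-2H-pyran-5-carboxylate | COC(=O)C1=CO[C@H](C)[C@@H](CO[Si](c2ccccc2)(c2ccccc2)C(C)(C)C)[C@@H]1CC(=O)OCCc1ccc(O)c(O)c1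
F6 | step 7 | dimethyl 2-[(2R,3R,4R)-3-{[tert-butyl(diphenyl)silyl]oxymethyl}-2-methyl-6-oxooxan-4-yl]propanedioate | C[C@H]1OC(=O)C[C@@H](C(C(=O)OC)C(=O)OC)[C@@H]1CO[Si](c1ccccc1)(c1ccccc1)C(C)(C)C
F7 | step 9 | methyl 2-[(2R,3R,4S)-3-{[tert-butyl(diphenyl)silyl]oxymethyl}-5-(dimethoxymethyl)-2-methyl-6-oxooxan-4-yl]acetate (mixture at C5) | C[C@H]1OC(=O)C(C(OC)OC)[C@@H](CC(=O)OC)[C@@H]1CO[Si](c1ccccc1)(c1ccccc1)C(C)(C)C
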